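**Retrosynthetic overview**

1. Numbering runs along the chain from C1 (alkyne CH) to C15 (methyl); one oxygen bridges C6/C9 (five-membered ring), the other C7/C12 (seven-membered ring). The last operations are the Z-enyne (C1–C3 added to a C4 aldehyde by Peterson olefination) and C13–Br (inversion of a 13R alcohol).
2. The five-membered ring is formed second: bromoetherification of a 2,7-trans-2,3,6,7-tetrahydrooxepine, in which C6–OH adds to C9 and Br to C10, anti.
3. The seven-membered ring is formed first, in the key step: a (5+2) annulation of a C12 aldehyde (C12–C15) with a C4–C11 chain that carries boron on C9 and a cis-epoxide on C6/C7. Allylboration makes C11–C12 and the Z C9=C10 alkene; the new alkoxide then opens the epoxide at C7 (O–C7) and releases C6–OH.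
4. Enabling feature: in the ring O–C12–C11–C10–C9–C8–C7 the trans O/Br pair on C9/C10 is the retron of a Z alkene flanked by the CH2 groups C8 and C11, and C7 has the oxygen-bearing neighbour C6. The ring is therefore an aldehyde O=C12 plus a five-carbon unit that is nucleophilic at C11 and electrophilic at C7.
5. Building blocks: a skipped diyne from but-3-yn-1-ol and 4-chlorobut-2-yn-1-ol (C4–C11), methyl (R)-2-hydroxybutanoate (C12–C15) and 1,3-bis(triisopropylsilyl)propyne (C1–C3).

Key step: step 9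

Remark on the chemistry: the target is taken as 6R,7R,9R,10R,12R,13S with a 3Z enyne, and the antipodes of the two chiral ligands (steps 4 and 6) are assumed to be those that deliver the stated configurations; the ligand sense is to be confirmed on first use. TBS = tert-butyl(dimethyl)silyl, TIPS = tri(propan-2-yl)silyl.

**Route**

Step 1
Reactants: 1 4-chlorobut-2-yn-1-ol
Product: 2 4-chlorobut-2-yn-1-yl methyl carbonate
Conditions: ClCO2Me, pyridine, CH2Cl2, 0 °C
Reagents that add atoms: methyl chloroformate COC(=O)Cl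
Why: O-acylation of the primary propargylic alcohol by a chloroformate should give the mixed carbonate that later serves as the leaving group for the allylic borylation; no stereocentre is involved.

Step 2
Reactants: 2 4-chlorobut-2-yn-1-yl methyl carbonate; 3 but-3-yn-1-ol
Product: 4 8-hydroxyocta-2,5-diyn-1-yl methyl carbonate
Conditions: CuI, Cs2CO3, DMF, 23 °C
Reagents that add atoms: none
Why: Copper-acetylide alkylation of a propargylic chloride (sp–sp3 coupling to a skipped diyne) should join C7 to C8 while the free hydroxyl and the carbonate stay spectators under the mild carbonate base.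

Step 3
Reactants: 4 8-hydroxyocta-2,5-diyn-1-yl methyl carbonate
Product: 5 (2Z,5Z)-8-hydroxyocta-2,5-dien-1-yl methyl carbonate
Conditions: H2 (1 atm), Pd/CaCO3 poisoned with Pb(OAc)2, quinoline, EtOAc, 23 °C
Reagents that add atoms: none
Why: Syn semi-hydrogenation of both triple bonds over poisoned palladium should give the Z,Z skipped diene, and the allylic carbonate is not expected to be hydrogenolysed on the poisoned catalyst.

Step 4
Reactants: 5 (2Z,5Z)-8-hydroxyocta-2,5-dien-1-yl methyl carbonate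
Product: 6 (2Z)-4-[(2S,3R)-3-(2-hydroxyethyl)oxiran-2-yl]but-2-en-1-yl methyl carbonate
Conditions: VO(O-i-Pr)3 (2 mol %), chiral C2-symmetric bis-hydroxamic acid ligand (4 mol %), cumene hydroperoxide, toluene, 23 °C
Reagents that add atoms: cumene hydroperoxide CC(C)(OO)c1ccccc1
Why: Hydroxyl-directed vanadium-catalysed asymmetric epoxidation of a Z homoallylic alcohol should deliver oxygen only to the C6=C7 alkene next to the free hydroxyl, the ligand setting both epoxide carbons (6R,7S, cis from the Z alkene), while the undirected carbonate-bearing alkene is left alone.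

Step 5
Reactants: 6 (2Z)-4-[(2S,3R)-3-(2-hydroxyethyl)oxiran-2-yl]but-2-en-1-yl methyl carbonate
Product: 7 (2Z)-4-[(2S,3R)-3-(2-TBS-oxyethyl)oxiran-2-yl]but-2-en-1-yl methyl carbonate
Conditions: TBSCl, imidazole, CH2Cl2, 23 °C
Reagents that add atoms: tert-butyldimethylsilyl chloride CC(C)(C)[Si](C)(C)Cl
Why: Silylation of the primary alcohol masks the C4 oxygen so that it cannot open the neighbouring epoxide later; no stereocentre is touched.

Step 6
Reactants: 7 (2Z)-4-[(2S,3R)-3-(2-TBS-oxyethyl)oxiran-2-yl]but-2-en-1-yl methyl carbonate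
Product: 8 (2R)-allyl pinacol boronate tert-butyl(dimethyl){2-[(2R,3S)-3-[(2R)-2-(4,4,5,5-tetramethyl-1,3,2-dioxaborolan-2-yl)but-3-en-1-yl]oxiran-2-yl]ethoxy}silane
Conditions: CuCl (5 mol %), (S,S)-QuinoxP* (5 mol %), KO-t-Bu (10 mol %), B2pin2, THF, 0 °C
Reagents that add atoms: bis(pinacolato)diboron CC1(C)OB(OC1(C)C)B1OC(C)(C)C(C)(C)O1
Why: Copper-catalysed γ-selective (SN2') allylic borylation of a Z allylic carbonate should place boron on C9 anti to the departing carbonate with the face chosen by the chiral bisphosphine (catalyst control, 9R), and the unactivated epoxide and silyl ether are expected to be inert to the boryl-copper species at 0 °C.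

Step 7
Reactants: 9 methyl (2R)-2-hydroxybutanoate
Product: 10 methyl (2R)-2-(TIPS-oxy)butanoate
Conditions: TIPSOTf, 2,6-lutidine, CH2Cl2, 0 °C
Reagents that add atoms: triisopropylsilyl triflate CC(C)[Si](OS(=O)(=O)C(F)(F)F)(C(C)C)C(C)C
Why: Silylation of the secondary hydroxyl with a bulky group that neither migrates to a neighbouring oxygen nor acts as an internal nucleophile later; the stereocentre (future C13) comes from the pool and is untouched.

Step 8
Reactants: 10 methyl (2R)-2-(TIPS-oxy)butanoate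
Product: 11 (2R)-2-(TIPS-oxy)butanal
Conditions: i-Bu2AlH, CH2Cl2, −78 °C
Reagents that add atoms: none
Why: Partial reduction of the α-silyloxy ester through the tetrahedral aluminium hemiacetal that is stable at −78 °C should stop at the aldehyde without epimerisation; the aldehyde is used directly.

Step 9
Reactants: 8 (2R)-allyl pinacol boronate; 11 (2R)-2-(TIPS-oxy)butanal
Product: 14 (1R)-3-(TBS-oxy)-1-[(2R,7R)-7-[(1R)-1-(TIPS-oxy)propyl]-2,3,6,7-tetrahydrooxepin-2-yl]propan-1-ol, via Z-homoallylic pinacol borate 12 (not isolated), via Z-homoallylic tributylstannyl ether 13 (not isolated)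
Conditions: toluene, 40 °C; then (Bu3Sn)2O, 110 °C; then Zn(OTf)2, 90 °C (one flask)
Reagents that add atoms: none
Why: Boronate 8 should add to aldehyde 11 through the closed six-membered chair of an allylboration (B–O–C12–C11–C10–C9) in which the C8 chain on the boron-bearing carbon sits axial to avoid the pinacol methyls, so that C11–C12 forms together with a Z C9=C10 alkene and the 9R centre is traded for 12R; (Bu3Sn)2O then exchanges the boron alkoxide 12 for the stannyl ether 13, whose oxygen opens the Zn(OTf)2-activated cis-epoxide at C7 by SN2 attack and releases the C6 hydroxyl. The closest known reaction types are the allylboration of aldehydes with α-substituted allyl pinacol boronates to Z-homoallylic alcohols and the (Bu3Sn)2O/Zn(OTf)2-promoted exo cyclisation of Z-hydroxy epoxides to α,α'-trans oxepenes. The one ring closed is the oxepene, by 7-exo-tet opening of the epoxide. C12 is controlled by the 9R boron-bearing carbon through the chair (1,3-chirality transfer), C7 by stereospecific inversion of the 7S epoxide carbon to 7R, C6 and C13 are carried in unchanged, and the ring alkene is Z through the axial preference. The step needs the Z chair over the E chair and attack at C7 over C6: the pinacol ester favours the axial chair, the E adduct (which has the opposite C12 configuration) cannot close a seven-membered ring and is removed as open-chain alcohol, and the exo mode at the nearer epoxide carbon gives the seven- and not the eight-membered ring. The Felkin preference of aldehyde 11 opposes the 12R chair, so the partition between the two chairs is the point to watch.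

Step 10
Reactants: 14 (1R)-3-(TBS-oxy)-1-[(2R,7R)-7-[(1R)-1-(TIPS-oxy)propyl]-2,3,6,7-tetrahydrooxepin-2-yl]propan-1-ol
Product: 15 (1R,3R,5R,6R,8R)-5-bromo-8-(2-TBS-oxyethyl)-3-[(1R)-1-(TIPS-oxy)propyl]-2,7-dioxabicyclo[4.2.1]nonane
Conditions: NBS, MeCN, 0 °C, dark
Reagents that add atoms: N-bromosuccinimide O=C1CCC(=O)N1Br
Why: Bromoetherification: the C6 hydroxyl, tethered to the lower face, should capture the reversibly formed bromonium ion at the nearer carbon C9 in a 5-exo mode while bromine ends on C10 on the opposite face (anti addition sets 9R and 10R), the bulky TIPS ether oxygen being too hindered to compete.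

Step 11
Reactants: 15 (1R,3R,5R,6R,8R)-5-bromo-8-(2-TBS-oxyethyl)-3-[(1R)-1-(TIPS-oxy)propyl]-2,7-dioxabicyclo[4.2.1]nonane
Product: 16 2-[(1R,3R,5R,6R,8R)-5-bromo-3-[(1R)-1-hydroxypropyl]-2,7-dioxabicyclo[4.2.1]nonan-8-yl]ethan-1-ol
Conditions: aq. HF (48 %), MeCN, 23 °C
Reagents that add atoms: none
Why: Acidic fluoride desilylation should remove both silyl ethers without base, so the secondary bromide and the bicyclic ether are not endangered.

Step 12
Reactants: 16 2-[(1R,3R,5R,6R,8R)-5-bromo-3-[(1R)-1-hydroxypropyl]-2,7-dioxabicyclo[4.2.1]nonan-8-yl]ethan-1-ol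
Product: 17 2-[(1R,3R,5R,6R,8R)-5-bromo-3-[(1R)-1-hydroxypropyl]-2,7-dioxabicyclo[4.2.1]nonan-8-yl]acetaldehyde
Conditions: TEMPO (10 mol %), PhI(OAc)2, CH2Cl2, 23 °C
Reagents that add atoms: none
Why: Oxoammonium (TEMPO) oxidation is selective for the primary alcohol, so the C4 aldehyde should form while the hindered secondary C13 hydroxyl stays free.

Step 13
Reactants: 17 2-[(1R,3R,5R,6R,8R)-5-bromo-3-[(1R)-1-hydroxypropyl]-2,7-dioxabicyclo[4.2.1]nonan-8-yl]acetaldehyde; 18 1,3-bis(triisopropylsilyl)prop-1-yne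
Product: 19 (1R)-1-[(1R,3R,5R,6R,8R)-5-bromo-8-[(2Z)-5-TIPS-pent-2-en-4-yn-1-yl]-2,7-dioxabicyclo[4.2.1]nonan-3-yl]propan-1-ol
Conditions: 18 (excess), n-BuLi, THF, −78 °C; then 17, −78 to −20 °C
Reagents that add atoms: none
Why: Peterson olefination with the lithiated bis-silyl propyne should give the Z enyne, because the bulky silyl groups steer the addition to the β-silyl alkoxide that collapses by syn elimination of silanolate to the Z alkene; the extra equivalent of reagent only deprotonates the free hydroxyl.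

Step 14
Reactants: 19 (1R)-1-[(1R,3R,5R,6R,8R)-5-bromo-8-[(2Z)-5-TIPS-pent-2-en-4-yn-1-yl]-2,7-dioxabicyclo[4.2.1]nonan-3-yl]propan-1-ol
Product: 20 [(3Z)-5-[(1R,3R,5R,6R,8R)-5-bromo-3-[(1S)-1-bromopropyl]-2,7-dioxabicyclo[4.2.1]nonan-8-yl]pent-3-en-1-yn-1-yl]tri(propan-2-yl)silane
Conditions: CBr4, P(n-Oct)3, toluene, 70 °C
Reagents that add atoms: carbon tetrabromide BrC(Br)(Br)Br
Why: Appel bromination: bromide should displace the alkoxyphosphonium ion by SN2 with inversion, turning the 13R alcohol into the 13S bromide.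

Step 15
Reactants: 20 [(3Z)-5-[(1R,3R,5R,6R,8R)-5-bromo-3-[(1S)-1-bromopropyl]-2,7-dioxabicyclo[4.2.1]nonan-8-yl]pent-3-en-1-yn-1-yl]tri(propan-2-yl)silane
Product: 21 (1R,3R,5R,6R,8R)-5-bromo-3-[(1S)-1-bromopropyl]-8-[(2Z)-pent-2-en-4-yn-1-yl]-2,7-dioxabicyclo[4.2.1]nonane (target)
Conditions: Bu4NF, THF, 0 °C
Reagents that add atoms: none
Why: Fluoride cleaves the alkynyl C–Si bond rapidly at 0 °C, and the short exposure should leave both secondary bromides and the Z alkene untouched.

**Compound list**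

1 | 4-chlorobut-2-yn-1-ol | OCC#CCCl | starting material
2 | 4-chlorobut-2-yn-1-yl methyl carbonate | COC(=O)OCC#CCCl | intermediate
3 | but-3-yn-1-ol | C#CCCO | starting material
4 | 8-hydroxyocta-2,5-diyn-1-yl methyl carbonate | COC(=O)OCC#CCC#CCCO | intermediate
5 | (2Z,5Z)-8-hydroxyocta-2,5-dien-1-yl methyl carbonate | COC(=O)OC/C=C\C/C=C\CCO | intermediate
6 | (2Z)-4-[(2S,3R)-3-(2-hydroxyethyl)oxiran-2-yl]but-2-en-1-yl methyl carbonate | COC(=O)OC/C=C\C[C@@H]1O[C@@H]1CCO | intermediate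
7 | (2Z)-4-[(2S,3R)-3-(2-{[tert-butyl(dimethyl)silyl]oxy}ethyl)oxiran-2-yl]but-2-en-1-yl methyl carbonate | COC(=O)OC/C=C\C[C@@H]1O[C@@H]1CCO[Si](C)(C)C(C)(C)C | intermediate
8 | tert-butyl(dimethyl){2-[(2R,3S)-3-[(2R)-2-(4,4,5,5-tetramethyl-1,3,2-dioxaborolan-2-yl)but-3-en-1-yl]oxiran-2-yl]ethoxy}silane | C=C[C@H](B1OC(C)(C)C(C)(C)O1)C[C@@H]1O[C@@H]1CCO[Si](C)(C)C(C)(C)C | intermediate
9 | methyl (2R)-2-hydroxybutanoate | CC[C@@H](O)C(=O)OC | starting material
10 | methyl (2R)-2-{[tri(propan-2-yl)silyl]oxy}butanoate | CC[C@@H](O[Si](C(C)C)(C(C)C)C(C)C)C(=O)OC | intermediate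
11 | (2R)-2-{[tri(propan-2-yl)silyl]oxy}butanal | CC[C@@H](O[Si](C(C)C)(C(C)C)C(C)C)C=O | intermediate
12 | 2-{[(3R,4R,6Z)-8-[(2S,3R)-3-(2-{[tert-butyl(dimethyl)silyl]oxy}ethyl)oxiran-2-yl]-3-{[tri(propan-2-yl)silyl]oxy}oct-6-en-4-yl]oxy}-4,4,5,5-tetramethyl-1,3,2-dioxaborolane | CC(C)(C)[Si](C)(C)OCC[C@H]1O[C@H]1C/C=C\C[C@@H](OB2OC(C)(C)C(C)(C)O2)[C@H](O[Si](C(C)C)(C(C)C)C(C)C)CC | intermediate
13 | tributyl{[(3R,4R,6Z)-8-[(2S,3R)-3-(2-{[tert-butyl(dimethyl)silyl]oxy}ethyl)oxiran-2-yl]-3-{[tri(propan-2-yl)silyl]oxy}oct-6-en-4-yl]oxy}stannane | CC(C)(C)[Si](C)(C)OCC[C@H]1O[C@H]1C/C=C\C[C@@H](O[Sn](CCCC)(CCCC)CCCC)[C@H](O[Si](C(C)C)(C(C)C)C(C)C)CC | intermediate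
14 | (1R)-3-{[tert-butyl(dimethyl)silyl]oxy}-1-[(2R,7R)-7-[(1R)-1-{[tri(propan-2-yl)silyl]oxy}propyl]-2,3,6,7-tetrahydrooxepin-2-yl]propan-1-ol | CC(C)(C)[Si](C)(C)OCC[C@@H](O)[C@H]1C/C=C\C[C@@H](O1)[C@H](O[Si](C(C)C)(C(C)C)C(C)C)CC | intermediate
15 | {2-[(1R,3R,5R,6R,8R)-5-bromo-3-[(1R)-1-{[tri(propan-2-yl)silyl]oxy}propyl]-2,7-dioxabicyclo[4.2.1]nonan-8-yl]ethoxy}(tert-butyl)dimethylsilane | CC(C)(C)[Si](C)(C)OCC[C@H]1O[C@@H]2C[C@H]1O[C@@H]([C@H](O[Si](C(C)C)(C(C)C)C(C)C)CC)C[C@H]2Br | intermediate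
16 | 2-[(1R,3R,5R,6R,8R)-5-bromo-3-[(1R)-1-hydroxypropyl]-2,7-dioxabicyclo[4.2.1]nonan-8-yl]ethan-1-ol | OCC[C@H]1O[C@@H]2C[C@H]1O[C@@H]([C@H](O)CC)C[C@H]2Br | intermediate
17 | 2-[(1R,3R,5R,6R,8R)-5-bromo-3-[(1R)-1-hydroxypropyl]-2,7-dioxabicyclo[4.2.1]nonan-8-yl]acetaldehyde | O=CC[C@H]1O[C@@H]2C[C@H]1O[C@@H]([C@H](O)CC)C[C@H]2Br | intermediate
18 | 1,3-bis[tri(propan-2-yl)silyl]prop-1-yne | CC(C)[Si](C(C)C)(C(C)C)CC#C[Si](C(C)C)(C(C)C)C(C)C | starting material
19 | (1R)-1-[(1R,3R,5R,6R,8R)-5-bromo-8-{(2Z)-5-[tri(propan-2-yl)silyl]pent-2-en-4-yn-1-yl}-2,7-dioxabicyclo[4.2.1]nonan-3-yl]propan-1-ol | CC(C)[Si](C(C)C)(C(C)C)C#C/C=C\C[C@H]1O[C@@H]2C[C@H]1O[C@@H]([C@H](O)CC)C[C@H]2Br | intermediate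
20 | {(3Z)-5-[(1R,3R,5R,6R,8R)-5-bromo-3-[(1S)-1-bromopropyl]-2,7-dioxabicyclo[4.2.1]nonan-8-yl]pent-3-en-1-yn-1-yl}tri(propan-2-yl)silane | CC(C)[Si](C(C)C)(C(C)C)C#C/C=C\C[C@H]1O[C@@H]2C[C@H]1O[C@@H]([C@@H](Br)CC)C[C@H]2Br | intermediate
21 | (1R,3R,5R,6R,8R)-5-bromo-3-[(1S)-1-bromopropyl]-8-[(2Z)-pent-2-en-4-yn-1-yl]-2,7-dioxabicyclo[4.2.1]nonane | C#C/C=C\C[C@H]1O[C@@H]2C[C@H]1O[C@@H]([C@@H](Br)CC)C[C@H]2Br | target

**Step count and risks**

Total step count: 15. Longest linear sequence: 13 (steps 1–6 and 9–15); steps 7–8 prepare the aldehyde in parallel.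

Steps most likely to fail:

Step 9 (key step). The addition partitions between the Z chair (12R, productive) and the E chair (12S, unable to cyclise), and the Felkin preference of the α-silyloxy aldehyde works against the Z chair; a slow exo closure would add to the loss. The fallback sets out from boronate 8 and replaces aldehyde 11 by commercial ethyl glyoxylate, which has no α-stereocentre and little steric demand, so that only the intrinsic axial preference operates. The same one-flask sequence (stannyl-ether stage kept short) should give ethyl (2R,7R)-7-[(1R)-3-{[tert-butyl(dimethyl)silyl]oxy}-1-hydroxypropyl]-2,3,6,7-tetrahydrooxepine-2-carboxylate F1. NBS in MeCN should then close the second ring to ethyl (1R,3R,5R,6R,8R)-5-bromo-8-(2-{[tert-butyl(dimethyl)silyl]oxy}ethyl)-2,7-dioxabicyclo[4.2.1]nonane-3-carboxylate F2. MeNH(OMe)·HCl with i-PrMgCl converts the ester into the Weinreb amide (1R,3R,5R,6R,8R)-5-bromo-8-(2-{[tert-butyl(dimethyl)silyl]oxy}ethyl)-N-methoxy-N-methyl-2,7-dioxabicyclo[4.2.1]nonane-3-carboxamide F3, and EtMgBr gives the ethyl ketone 1-[(1R,3R,5R,6R,8R)-5-bromo-8-(2-{[tert-butyl(dimethyl)silyl]oxy}ethyl)-2,7-dioxabicyclo[4.2.1]nonan-3-yl]propan-1-one F4. Felkin-controlled reduction with Li(s-Bu)3BH at −78 °C (hydride anti to the ring oxygen) should set 13R in (1R)-1-[(1R,3R,5R,6R,8R)-5-bromo-8-(2-{[tert-butyl(dimethyl)silyl]oxy}ethyl)-2,7-dioxabicyclo[4.2.1]nonan-3-yl]propan-1-ol F5. Aqueous HF in MeCN removes the silyl group and the sequence comes back to the route at diol 16.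

Step 10. The wanted closure at C9 competes with closure at C10 (six-membered mode), with capture of the bromonium ion by the silyl ether oxygen on C13, and with allylic bromination. The fallback sets out from oxepene alcohol 14 and forms the C9–O bond reversibly by alkoxymercuration: Hg(OCOCF3)2 in MeCN at −20 °C, then aq. KBr, should give the anti adduct bromo[(1R,3R,5R,6R,8R)-8-(2-{[tert-butyl(dimethyl)silyl]oxy}ethyl)-3-[(1R)-1-{[tri(propan-2-yl)silyl]oxy}propyl]-2,7-dioxabicyclo[4.2.1]nonan-5-yl]mercury F6 under thermodynamic control. Brominolysis of the C–Hg bond with Br2 in pyridine (polar conditions, retention at carbon) comes back to the route at bromide 15.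

Step 14. The activated C13 alcohol may ionise with help from the neighbouring ring oxygen (loss of clean inversion or ring rearrangement) or eliminate. The fallback sets out from alcohol 19 and separates activation from displacement: ClCH2SO2Cl and 2,6-lutidine in CH2Cl2 at 0 °C should give (1R)-1-[(1R,3R,5R,6R,8R)-5-bromo-8-{(2Z)-5-[tri(propan-2-yl)silyl]pent-2-en-4-yn-1-yl}-2,7-dioxabicyclo[4.2.1]nonan-3-yl]propyl chloromethanesulfonate F7. LiBr in THF at 40 °C then displaces the sulfonate by SN2 with inversion and comes back to the route at dibromide 20.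

**Further compounds**

F1 | step 9 | ethyl (2R,7R)-7-[(1R)-3-{[tert-butyl(dimethyl)silyl]oxy}-1-hydroxypropyl]-2,3,6,7-tetrahydrooxepine-2-carboxylate | CC(C)(C)[Si](C)(C)OCC[C@@H](O)[C@H]1C/C=C\C[C@@H](O1)C(=O)OCC
F2 | step 9 | ethyl (1R,3R,5R,6R,8R)-5-bromo-8-(2-{[tert-butyl(dimethyl)silyl]oxy}ethyl)-2,7-dioxabicyclo[4.2.1]nonane-3-carboxylate | CC(C)(C)[Si](C)(C)OCC[C@H]1O[C@@H]2C[C@H]1O[C@@H](C(=O)OCC)C[C@H]2Br
F3 | step 9 | (1R,3R,5R,6R,8R)-5-bromo-8-(2-{[tert-butyl(dimethyl)silyl]oxy}ethyl)-N-methoxy-N-methyl-2,7-dioxabicyclo[4.2.1]nonane-3-carboxamide | CC(C)(C)[Si](C)(C)OCC[C@H]1O[C@@H]2C[C@H]1O[C@@H](C(=O)N(C)OC)C[C@H]2Br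
F4 | step 9 | 1-[(1R,3R,5R,6R,8R)-5-bromo-8-(2-{[tert-butyl(dimethyl)silyl]oxy}ethyl)-2,7-dioxabicyclo[4.2.1]nonan-3-yl]propan-1-one | CC(C)(C)[Si](C)(C)OCC[C@H]1O[C@@H]2C[C@H]1O[C@@H](C(=O)CC)C[C@H]2Br
F5 | step 9 | (1R)-1-[(1R,3R,5R,6R,8R)-5-bromo-8-(2-{[tert-butyl(dimethyl)silyl]oxy}ethyl)-2,7-dioxabicyclo[4.2.1]nonan-3-yl]propan-1-ol | CC(C)(C)[Si](C)(C)OCC[C@H]1O[C@@H]2C[C@H]1O[C@@H]([C@H](O)CC)C[C@H]2Br
F6 | step 10 | bromo[(1R,3R,5R,6R,8R)-8-(2-{[tert-butyl(dimethyl)silyl]oxy}ethyl)-3-[(1R)-1-{[tri(propan-2-yl)silyl]oxy}propyl]-2,7-dioxabicyclo[4.2.1]nonan-5-yl]mercury | CC(C)(C)[Si](C)(C)OCC[C@H]1O[C@@H]2C[C@H]1O[C@@H]([C@H](O[Si](C(C)C)(C(C)C)C(C)C)CC)C[C@H]2[Hg]Br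
F7 | step 14 | (1R)-1-[(1R,3R,5R,6R,8R)-5-bromo-8-{(2Z)-5-[tri(propan-2-yl)silyl]pent-2-en-4-yn-1-yl}-2,7-dioxabicyclo[4.2.1]nonan-3-yl]propyl chloromethanesulfonate | CC(C)[Si](C(C)C)(C(C)C)C#C/C=C\C[C@H]1O[C@@H]2C[C@H]1O[C@@H]([C@H](OS(=O)(=O)CCl)CC)C[C@H]2Br
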